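Start from the slowness of the south run and ask what holds its curve down.

| flask | substrate | free catalyst | time |
|---|---|---|---|
| south | 300 mM | 24.0 mM |  |
| south-west | 150 mM | 24.0 mM |  |
| north-west | 300 mM | 12.0 mM |  |
| north | 600 mM | 7.90 mM | 17 min |

| run | time / min | [target] / mM |
|---|---|---|
| south run | 0.61 | 10.9 |
| south run | 1.8 | 22.9 |
| south run | 3.5 | 39.8 |
| south run | 5.6 | 62.8 |
| south run | 8.0 | 80.7 |
| south run | 11 | 96.5 |
| south run | 14 | 110.3 |
| south run | 17 | 112.8 |
| south-west run | 0.61 | 2.2 |
| south-west run | 1.8 | 10.5 |
| south-west run | 3.5 | 19.0 |
| south-west run | 5.6 | 33.3 |
| south-west run | 8.0 | 35.3 |
| south-west run | 11 | 47.1 |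
| south-west run | 14 | 49.5 |
| south-west run | 17 | 52.0 |
| north-west run | 0.61 | 1.9 |
| north-west run | 1.8 | 10.3 |
| north-west run | 3.5 | 25.1 |
| north-west run | 5.6 | 34.9 |
| north-west run | 8.0 | 43.7 |
| north-west run | 11 | 56.9 |
| north-west run | 14 | 65.4 |
| north-west run | 17 | 75.3 |

(each reading ± 2 mM)

- the power of [free catalyst] that the first rate follows, about the charge of the south run; measure it at two percent of substrate made into target
- the power of [substrate] that the first rate follows, about the charge of the south run; measure it at two percent of substrate made into target (one fixed amount of target, the same in the runs compared)
- target in the north run at 17 min, as a share of the substrate charged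
- which of these the readings show (a little impurity takes part of the catalyst at once / nothing beyond the main steps / the product decays / the catalyst dies by itself / the loaded catalyst dies)

Treat the flask as two lags in series. The first is the filling time: the substrate charge over the first rate. Take the chord to 3.5 min in the south run, 11.4 mM min⁻¹, and 300 mM of substrate gives 26.4 min. At 5.6 min, the south-west run, with half the substrate, and the north-west run, with half the catalyst, have each made about half the south run's target. So take c(substrate) as falling in a pseudo-first-order way: the charge drops out of the filling time and the catalyst divides it. The north run then has 80.1 min.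

The second lag is the loss of target. At 14 min in the south run, 58.8% of the substrate remains on this reckoning, so target forms at 6.69 mM min⁻¹. The readings around that time rise at 2.72 mM min⁻¹. Read the gap as decay rather than dying catalyst, since at 17 min the north-west run holds 0.668 of the south run's target on a catalyst ratio of 0.500. Dividing 110.3 mM of target by that gap gives 27.8 min, the target's lifetime.

In the north run the filling time is longer than this lifetime, so the two lags give my figure of 14.1% at 17 min. The forecast, on the grounds that “South and south-west stall at the same fraction”, says the product decays, with orders of 1 in catalyst and 0.95 in substrate. Its 16.7% is higher than my figure.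

The north run gives 14.1% of its substrate as target, the orders are 0.93 in catalyst and 0.87 in substrate, and the answer is that the product decays. A fit with the main steps alone leaves residuals of 3.0 scatters and forecasts 20.0% for the north run. Target in the north run is on average about 8.50 min old at 17 min, and the lifetime read off the south run, 27.8 min, puts the surviving share of it at about 73.7%.

    free catalyst + substrate ⇌ catalyst-substrate complex, settled at all times (8.510 L mol⁻¹)
    catalyst-substrate complex + substrate ⇌ doubly bound catalyst, settled at all times (3.510 L mol⁻¹)
    doubly bound catalyst → target + catalyst-substrate complex (1.452 min⁻¹)
    target → decomposed product (0.03966 min⁻¹)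

In the south-west run, the filling time of 26.4 min and the same lifetime give 51.6 mM at 17 min, where the reading is 52.0 mM.

The readings come from a simulation from invented constants.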